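Starting material leaves by two routes, to product with dissolved gas and to quenched substrate with protic impurity, so the easy first step is to compare the two.

solid substrate 0.40 M; gas phase 99 mM (held); protic impurity 0.400 M; time 40 h

* product at 40 h, in percent of the solid substrate charged
* the change that raises the amount of product at 40 h, in percent of the solid substrate charged most ("none" if none brings more than 2 percentage points) (Sunday's / Saturday's / Tuesday's / Wednesday's / none)
* amount of product at 40 h, in percent of the solid substrate charged, after Sunday's

- Sunday's: doubling the solubility in step 4, all else as stated
- Saturday's: doubling the transfer coefficient of step 1, all else as stated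
- Tuesday's: doubling the saturation concentration of gas phase, all else as stated
- Wednesday's: doubling the dissolution coefficient of step 4, all else as stated

- as a solid, counted per litre of solution: solid substrate
- at the start none of the gas is dissolved
- at the start none of the solid substrate is in solution
- run time (flask): 40 h

    gas phase ⇌ dissolved gas, rate k1*(csat - [dissolved gas]) (k1 = 7.9 × 10⁻⁵ s⁻¹, csat = 99 mM)
    starting material + dissolved gas → product (k2 = 9.9 × 10⁻⁵ L mol⁻¹ s⁻¹)
    starting material + protic impurity → quenched substrate (k3 = 5.5 × 10⁻⁵ L mol⁻¹ s⁻¹)
    solid substrate ⇌ starting material, rate k4*(cs4 - [starting material]) while solid is left; crystals form when [starting material] > cs4 (cs4 = 0.20 M, k4 = 2.9 × 10⁻⁵ s⁻¹)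

With the gas at saturation and the impurity as charged, the product route runs at 0.445 of the quench route; we carry this branch ratio, a selectivity factor.

Our own reckoning replaces the curves by means. We guess the impurity at 0.7 of its charge on average, so starting material is lost at 0.0907 h⁻¹. Against dissolution it then levels at 26.8% of the charge after a lag of 5.12 h, and the gas stands at 88.2% of saturation. Feeding at that level for the run less the lag turns over 84.6% of the charge. The mean share going to product is 35.9%, so we expect 30.4% product. Tuesday's doubles the ratio, which at the same turnover gives a share of 52.9% and 44.8% product.

The forecast gave 28%, lower than our figure, with 32.6% after Sunday's and Tuesday's as the best change, “clearly the largest gain”.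

The flask gives 27.9%, and 32.0% after Sunday's. The best change is Tuesday's, with a gain of 18 percentage points against 4.1 points for Sunday's.

The readings can now replace our guessed means. In this flask at 40.0 h, quenched substrate stands at 51.7%, the midpoint of the impurity's start and end values is 74.1% of its charge, and the gas is 0.0883 M. Quenched substrate times the ratio, scaled by gas over saturation and divided by that midpoint, gives 27.7% product, against 27.9%. The gas lay lower early, 0.0656 M at 4.00 h, when product was 0.568%. In the same flask read at 25 h, quenched substrate 33.8%, impurity 66.2% and gas 0.0875 M give 16.0%, and that reading holds 15.5% product.

Its constants are invented; the result is computed.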